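The earlier runs and the new flask were generated by integration for an exercise, noise included.

At 4.00 h the west run reads X 12.0 % of the Q and L charged. The flask differs from it in its Z charge.

all flasks: Q 0.020 M; L 0.020 M; D 0.20 mM
- east: Z 0.0060 M; run made earlier
- west: Z 0.0090 M; run made earlier
- flask: Z 0.0120 M

- east (time / h: X / %, Q / %): 0.833: 4.7, 47.0; 1.50: 5.2, 46.4; 2.50: 6.4, 45.2; 3.00: 9.7, 45.8; 4.00: 9.8, 45.6
- west (time / h: X / %, Q / %): 0.333: 3.2, 48.1; 1.00: 7.6, 44.2; 2.00: 10.0, 43.9; 3.00: 11.7, 43.4; 4.00: 12.0, 42.4

(each reading ± 1 percentage point)

- D is single-handed; Q and L are mirror images of each other, charged as a racemate, each of them at the stated concentration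
- what may be going on: D <-> E; Q <-> L; Z + D + L -> D + J; Z + D + Q -> D + X
- no earlier run changes the charge of D; that part of a forecast is a guess

1. apparent order in D when 5.0 % of the Q and L together are converted (percent change of the rate of making X for one percent more D charged)

Z is the limiting reagent, and each X or J uses one Z. So I carry the Z ceiling, the fraction of the Q and L charge that the Z charge can convert: 30.0 %. The Z left is one minus conversion over ceiling. At 5.0 % conversion in the flask that is 83.3 % of the Z charge. That figure contains no D, so changing the D charge leaves it as it is. So Z adds nothing to the order at that conversion. My reckoning starts from an order of one, with the rate following D, and goes a little above one if more D gets there sooner and less of it has become E.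

The forecast gives 1.15, with a range of 0.85 to 1.45, taking the look as reached sooner with more D, “when less catalyst has gone to E”.

The flask gives 1.2, inside that range.

    D ⇌ E (K = 3.10, k = 0.400 h⁻¹)
    Q ⇌ L (k = 0.870 h⁻¹)
    Z + D + L → D + J (k = 1200 L² mol⁻² h⁻¹)
    Z + D + Q → D + X (k = 1.10 × 10⁵ L² mol⁻² h⁻¹)

The flask reaches the look at 0.470 h, and E holds 14.4 % of its catalyst at 0.400 h. At 40.0 h the flask has X 29.0 % and J 0.328 % against the ceiling of 30.0 %, with Z at 2.23 % of its charge. The west ceiling is 22.5 %, so X read at 12.0 % at 4.00 h leaves about 46.7 % of the west Z, counting X alone.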